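Guaiane numbering: cyclopentenone C1–C5 (C3=O, C4–Me), seven-membered ring C1, C5–C10 (C7–C11 carbinol, C8–O, C10–Me). The seven-membered ring is cut at C6–C7 and C9–C10 into an s-cis-locked diene (C6=C5–C1=C10) on the five-membered ring and a siloxyvinyl carbenoid (C7–C8–C9). In one operation, Rh2(R-PTAD)4-catalysed cyclopropanation of the C5=C6 methylene and strain-driven Cope rearrangement of the spiro cis-divinylcyclopropane (a formal (4+3) cycloaddition) close the ring, set C10, and install O8, the C7 carboxyl carbon (later C11) and the C1=C5 alkene that becomes the C4=C5 enone; this exploits the β-keto ester retron O8/C11 beside the cyclopentenone. The precursor is an achiral ethoxy triene.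

Key step: step 6

Assumption: Rh2(R-PTAD)4, dirhodium tetrakis[(R)-(1-adamantyl)(phthalimido)acetate], is taken to deliver the (10S) series in step 6; should the sense of induction prove opposite, Rh2(S-PTAD)4 is used and nothing else changes.

Step 1
Reactants: 1 2-methylcyclopentane-1,3-dione
Product: 2 3-ethoxy-2-methylcyclopent-2-en-1-one
Conditions: EtOH, p-TsOH (cat.), toluene, reflux, Dean–Stark
Reagents that add atoms: ethanol CCO
Why: Acid-catalysed enol etherification of the enolised 1,3-dione (vinylogous esterification) is driven by azeotropic removal of water and forms no stereocentre.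

Step 2
Reactants: 2 3-ethoxy-2-methylcyclopent-2-en-1-one
Product: 5 (E)-3-ethoxy-5-ethylidene-2-methylcyclopent-2-en-1-one, via lithium aldolate 3 (not isolated), via aldol mesylate 4 (not isolated)
Conditions: LiN(iPr)2 (1.1 equiv), THF, −78 °C; CH3CHO, −78 °C; MsCl, −78 → 0 °C; DBU, 25 °C
Reagents that add atoms: acetaldehyde CC=O
Why: Kinetic deprotonation of the vinylogous ester at the α′-methylene (Stork–Danheiser enolate), aldol addition, mesylation in the flask and E1cB elimination should give the thermodynamically favoured E-ethylidene enone (methyl anti to the carbonyl carbon), the geometry needed later for an unhindered Cope step.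

Step 3
Reactants: 5 (E)-3-ethoxy-5-ethylidene-2-methylcyclopent-2-en-1-one
Product: 6 (E)-1-ethoxy-4-ethylidene-2-methyl-3-methylidenecyclopent-1-ene
Conditions: Cp2Ti(μ-Cl)(μ-CH2)AlMe2 (Tebbe reagent, 1.3 equiv), pyridine (0.2 equiv), THF/toluene, −40 → 0 °C; 15% aq NaOH quench; filtration through basic alumina; used at once
Reagents that add atoms: Tebbe reagent Cp2Ti(μ-Cl)(μ-CH2)AlMe2, open form C[Al](C)C[Ti](Cl)(C1C=CC=C1)C1C=CC=C1
Why: Tebbe methylenation converts electron-rich, enolisable vinylogous-ester carbonyls into methylidene groups without protic acid or strong base, so the acid-labile cross-conjugated trienol ether should survive a basic quench, and no stereocentre is formed.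

Step 4
Reactants: 7 methyl 3-oxobutanoate
Product: 8 methyl 2-diazo-3-oxobutanoate
Conditions: 4-acetamidobenzenesulfonyl azide (p-ABSA), Et3N, MeCN, 0 → 25 °C
Reagents that add atoms: 4-acetamidobenzenesulfonyl azide CC(=O)Nc1ccc(cc1)S(=O)(=O)N=[N+]=[N-]
Why: Regitz diazo transfer to the active methylene of a β-keto ester is reliable and forms no stereocentre.

Step 5
Reactants: 8 methyl 2-diazo-3-oxobutanoate
Product: 9 methyl 3-[(tert-butyldimethylsilyl)oxy]-2-diazobut-3-enoate
Conditions: TBSOTf, Et3N, CH2Cl2, 0 °C
Reagents that add atoms: tert-butyldimethylsilyl trifluoromethanesulfonate CC(C)(C)[Si](C)(C)OS(=O)(=O)C(F)(F)F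
Why: Soft enolisation and O-silylation of the acetyl group gives the 2-siloxyvinyl diazoacetate, a donor/acceptor carbenoid precursor, while the diazo ester is untouched.

Step 6
Reactants: 6 (E)-1-ethoxy-4-ethylidene-2-methyl-3-methylidenecyclopent-1-ene; 9 methyl 3-[(tert-butyldimethylsilyl)oxy]-2-diazobut-3-enoate
Product: 12 methyl (8S)-2-ethoxy-3,8-dimethyl-6-oxo-1,4,5,6,7,8-hexahydroazulene-5-carboxylate, via spiro cis-divinylcyclopropane 10 (not isolated), via cycloheptadiene silyl enol ether 11 (not isolated)
Conditions: Rh2(R-PTAD)4 (1 mol %), 6 (1.5 equiv), hexanes, 9 added over 2 h at −26 °C, then 25 → 45 °C; then TBAF (1.1 equiv), THF, 0 °C; water work-up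
Reagents that add atoms: none
Why: Loss of N2 from 9 gives a rhodium-bound siloxyvinyl carbenoid that should cyclopropanate the exocyclic C5=C6 methylene of 6 (C6 is the unhindered, most nucleophilic terminus of the 1-ethoxydiene, whereas the trisubstituted C1=C10 and tetrasubstituted C3=C4 alkenes are too hindered for a donor/acceptor carbenoid) to give spiro cis-divinylcyclopropane 10, which undergoes a strain-releasing [3,3] Cope rearrangement (C5–C7 broken, C9–C10 formed) to 11 before fluoride unmasks the C8 ketone. The closest known reaction type is the tandem cyclopropanation/Cope rearrangement of vinylcarbenoids with dienes, the formal (4+3) cycloaddition, including its enantioselective variant with siloxyvinyl diazoacetates. The seven-membered ring is closed in the sigmatropic step through a boat-like six-electron transition state after C6–C7 was made in the cyclopropanation, and the spiro junction holds the C1=C10 alkene in the s-cis orientation over the cyclopropane that this transition state needs. C10 is the only stereocentre formed and is set by transfer of the catalyst-controlled cyclopropane configuration through the boat, with the E-methyl group pointing outward and only hydrogen atoms pointing inward. The step needs site selectivity (secured as above), a cis relation of the siloxyvinyl group and C1 on the cyclopropane (the donor group of such carbenoids is delivered cis to an alkenyl substituent, and a Cope path through C3=C4 would require an anti-Bredt alkene and is closed), and suppression of carbenoid dimerisation and vinylogous attack, which slow addition in a hydrocarbon solvent with excess diene should secure.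

Step 7
Reactants: 12 methyl (8S)-2-ethoxy-3,8-dimethyl-6-oxo-1,4,5,6,7,8-hexahydroazulene-5-carboxylate
Product: 13 methyl (5S,6R,8S)-2-ethoxy-6-hydroxy-3,8-dimethyl-1,4,5,6,7,8-hexahydroazulene-5-carboxylate
Conditions: NaBH4 (1.5 equiv), MnCl2 (2 equiv), MeOH, −40 → −20 °C; pH 7 buffer work-up
Reagents that add atoms: none
Why: Chelation-controlled hydride reduction of the α-substituted β-keto ester should deliver hydride to C8 on the ring face opposite the ester (cis-hydroxy ester), and because C7 epimerises through the enol while the C10 methyl group also directs hydride to the opposite face, the 7,10-cis epimer should react fastest (dynamic kinetic resolution) to give the 7,8,10-all-cis isomer (7S,8R in guaiane numbering).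

Step 8
Reactants: 13 methyl (5S,6R,8S)-2-ethoxy-6-hydroxy-3,8-dimethyl-1,4,5,6,7,8-hexahydroazulene-5-carboxylate
Product: 15 (5S,6R,8S,8aR)-6-hydroxy-5-(2-hydroxypropan-2-yl)-3,8-dimethyl-4,5,6,7,8,8a-hexahydroazulen-2(1H)-one, via ethoxydiene diol 14 (not isolated)
Conditions: MeMgBr (6 equiv), THF, −20 → 25 °C; then 1 M aq HCl, THF, 25 °C, 12 h
Reagents that add atoms: methylmagnesium bromide C[Mg]Br; water O
Why: Double Grignard addition to the ester of the magnesium alkoxide should give tertiary carbinol 14, and the acidic work-up hydrolyses the cyclopentadienyl ethyl ether (Stork–Danheiser-type unmasking) to the tetrasubstituted C4=C5 enone, the thermodynamic sink for all double-bond isomers of the diene, with C1, a γ-position that epimerises through the dienol, expected to settle in the 1,10-trans arrangement (C2 and the C10 methyl both pseudo-equatorial) of the target.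

Step 9
Reactants: 15 (5S,6R,8S,8aR)-6-hydroxy-5-(2-hydroxypropan-2-yl)-3,8-dimethyl-4,5,6,7,8,8a-hexahydroazulen-2(1H)-one
Product: 16 (5S,6R,8S,8aR)-5-(2-hydroxypropan-2-yl)-3,8-dimethyl-2-oxo-1,2,4,5,6,7,8,8a-octahydroazulen-6-yl 2-methylprop-2-enoate
Conditions: methacryloyl chloride (1.5 equiv), Et3N, DMAP (0.1 equiv), BHT (trace), CH2Cl2, −20 → 0 °C
Reagents that add atoms: methacryloyl chloride C=C(C)C(Cl)=O
Why: DMAP-catalysed acylation at low temperature should discriminate the secondary C8 hydroxyl from the tertiary C11 hydroxyl and proceeds with retention at C8.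

Step 10
Reactants: 16 (5S,6R,8S,8aR)-5-(2-hydroxypropan-2-yl)-3,8-dimethyl-2-oxo-1,2,4,5,6,7,8,8a-octahydroazulen-6-yl 2-methylprop-2-enoate
Product: 17 (5S,6R,8S,8aR)-5-(2-acetoxypropan-2-yl)-3,8-dimethyl-2-oxo-1,2,4,5,6,7,8,8a-octahydroazulen-6-yl 2-methylprop-2-enoate
Conditions: Ac2O (10 equiv), DMAP (1 equiv), Et3N, CH2Cl2, 40 °C
Reagents that add atoms: acetic anhydride CC(=O)OC(C)=O
Why: Steglich-type DMAP-catalysed acetylation with excess anhydride should esterify the hindered tertiary alcohol without touching the enone or the methacrylate and creates no stereocentre.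

Compound list
1 | 2-methylcyclopentane-1,3-dione | CC1C(=O)CCC1=O | starting material
2 | 3-ethoxy-2-methylcyclopent-2-en-1-one | CCOC1=C(C)C(=O)CC1 | intermediate
3 | lithium 1-(4-ethoxy-3-methyl-2-oxocyclopent-3-en-1-yl)ethan-1-olate (lithium aldolate, racemic diastereomer mixture) | [Li+].CC([O-])C1CC(OCC)=C(C)C1=O | intermediate
4 | 1-(4-ethoxy-3-methyl-2-oxocyclopent-3-en-1-yl)ethyl methanesulfonate (racemic diastereomer mixture) | CC(OS(C)(=O)=O)C1CC(OCC)=C(C)C1=O | intermediate
5 | (E)-3-ethoxy-5-ethylidene-2-methylcyclopent-2-en-1-one | C/C=C1/C(=O)C(C)=C(OCC)C1 | intermediate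
6 | (E)-1-ethoxy-4-ethylidene-2-methyl-3-methylidenecyclopent-1-ene (achiral triene) | C/C=C1/C(=C)C(C)=C(OCC)C1 | intermediate
7 | methyl 3-oxobutanoate (methyl acetoacetate) | CC(=O)CC(=O)OC | starting material
8 | methyl 2-diazo-3-oxobutanoate | CC(=O)C(=[N+]=[N-])C(=O)OC | intermediate
9 | methyl 3-[(tert-butyldimethylsilyl)oxy]-2-diazobut-3-enoate | C=C(O[Si](C)(C)C(C)(C)C)C(=[N+]=[N-])C(=O)OC | intermediate
10 | methyl 1-{1-[(tert-butyldimethylsilyl)oxy]ethenyl}-5-ethoxy-7-[(E)-ethylidene]-4-methylspiro[2.4]hept-4-ene-1-carboxylate, siloxyvinyl group cis to the ethylidene-bearing ring carbon on the cyclopropane, absolute configuration as in the SMILES | C/C=C1\CC(OCC)=C(C)[C@@]12C[C@@]2(C(=O)OC)C(=C)O[Si](C)(C)C(C)(C)C | intermediate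
11 | methyl (8S)-6-[(tert-butyldimethylsilyl)oxy]-2-ethoxy-3,8-dimethyl-1,4,7,8-tetrahydroazulene-5-carboxylate | C[C@H]1CC(O[Si](C)(C)C(C)(C)C)=C(C(=O)OC)CC2=C1CC(OCC)=C2C | intermediate
12 | methyl (8S)-2-ethoxy-3,8-dimethyl-6-oxo-1,4,5,6,7,8-hexahydroazulene-5-carboxylate (C5 epimers and enol in equilibrium) | C[C@H]1CC(=O)C(C(=O)OC)CC2=C1CC(OCC)=C2C | intermediate
13 | methyl (5S,6R,8S)-2-ethoxy-6-hydroxy-3,8-dimethyl-1,4,5,6,7,8-hexahydroazulene-5-carboxylate (ester, hydroxyl and methyl all cis) | O[C@@H]1C[C@H](C)C2=C(C[C@@H]1C(=O)OC)C(C)=C(OCC)C2 | intermediate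
14 | (5S,6R,8S)-2-ethoxy-5-(2-hydroxypropan-2-yl)-3,8-dimethyl-1,4,5,6,7,8-hexahydroazulen-6-ol | O[C@@H]1C[C@H](C)C2=C(C[C@@H]1C(C)(C)O)C(C)=C(OCC)C2 | intermediate
15 | (5S,6R,8S,8aR)-6-hydroxy-5-(2-hydroxypropan-2-yl)-3,8-dimethyl-4,5,6,7,8,8a-hexahydroazulen-2(1H)-one | O[C@@H]1C[C@H](C)[C@H]2CC(=O)C(C)=C2C[C@@H]1C(C)(C)O | intermediate
16 | (5S,6R,8S,8aR)-5-(2-hydroxypropan-2-yl)-3,8-dimethyl-2-oxo-1,2,4,5,6,7,8,8a-octahydroazulen-6-yl 2-methylprop-2-enoate | C=C(C)C(=O)O[C@@H]1C[C@H](C)[C@H]2CC(=O)C(C)=C2C[C@@H]1C(C)(C)O | intermediate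
17 | (5S,6R,8S,8aR)-5-(2-acetoxypropan-2-yl)-3,8-dimethyl-2-oxo-1,2,4,5,6,7,8,8a-octahydroazulen-6-yl 2-methylprop-2-enoate (CNP0318307.1) | C=C(C)C(=O)O[C@@H]1C[C@H](C)[C@H]2CC(=O)C(C)=C2C[C@@H]1C(C)(C)OC(C)=O | target

Total step count: 10. Longest linear sequence: 8 steps (steps 1–3 and 6–10 from 1); the diazo partner 9 takes 2 steps (4 and 5).

Steps most likely to fail

Step 6. The electrophilic rhodium carbenoid may attack the very electron-rich trienol ether stepwise through a zwitterion (formal (3+2) annulation, vinylogous addition or allylic C–H insertion at C2) instead of cyclopropanating it. Incomplete cis selectivity in the cyclopropanation would also force the rearrangement through reversible homolysis of the C5–C7 bond and erode the enantiomeric purity at C10. The fallback replaces the enol ether by a ketal, so that the diene is an ordinary 1,2-dialkylidenecyclopentane. Setting out from 5, transketalisation with ethylene glycol (PPTS, toluene, reflux, ethanol distilled off) should give the keto ketal (E)-8-ethylidene-6-methyl-1,4-dioxaspiro[4.4]nonan-7-one F1. Methylenation with Cp2Ti(μ-Cl)(μ-CH2)AlMe2 should then give the ketal diene F2. The same Rh2(R-PTAD)4-catalysed cyclopropanation/Cope sequence with 9 should give the ketal silyl enol ether F3, and TBAF the ketal β-keto ester F4. NaBH4/MnCl2 should give the ketal hydroxy ester F5 and MeMgBr the ketal diol F6. Aqueous HCl then removes the ketal and moves the C1=C5 alkene into conjugation, which comes back to the route at 15. The extra C4 stereocentre of F1 to F6 is carried as a mixture and disappears in the last operation.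

Step 7. Facial discrimination by the remote C10 methyl group may be poor, or C7 may epimerise too slowly relative to reduction, so that hydride is delivered to both faces of C8. The fallback moves the control from the substrate to a catalyst. Setting out from 12, asymmetric transfer hydrogenation under dynamic kinetic resolution with RuCl(p-cymene)[(S,S)-TsDPEN] or its (R,R) enantiomer, whichever is matched with C10, and HCO2Na in H2O/CH2Cl2 at 30 °C should give the cis-hydroxy ester with the C8 configuration fixed by the ligand; the neutral medium is tolerated by the enol ether. It comes back to the route at 13 and makes no new compound.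

Step 8. Double addition to the hindered ester beside a magnesium alkoxide may stall through enolisation or retro-aldol cleavage of the intermediate β-alkoxy methyl ketone, and protonation at C1 under the acidic work-up may stay under kinetic control. The fallback separates protection, addition and equilibration. Setting out from 13, TESCl/imidazole in DMF should give the triethylsilyl ether F7, and MeLi/CeCl3 in THF at −78 °C the silyl-protected carbinol F8. 1 M HCl in THF then removes the silyl group and the enol ether and comes back to the route at 15. Any C1 epimer F9 left by kinetic protonation is converted into 15 by equilibration through the dienolate with NaOMe in MeOH.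

Further compounds
F1 | step 6 | (E)-8-ethylidene-6-methyl-1,4-dioxaspiro[4.4]nonan-7-one (racemic) | C/C=C1/C(=O)C(C)C2(OCCO2)C1
F2 | step 6 | (E)-8-ethylidene-6-methyl-7-methylidene-1,4-dioxaspiro[4.4]nonane (racemic) | C/C=C1/C(=C)C(C)C2(OCCO2)C1
F3 | step 6 | ketal silyl enol ether: as 11 but with C3 as a 1,3-dioxolane ketal and C4 as CH(CH3), (10S), C4 epimers | C[C@H]1CC(O[Si](C)(C)C(C)(C)C)=C(C(=O)OC)CC2=C1CC1(OCCO1)C2C
F4 | step 6 | ketal β-keto ester: as 12 but with C3 as a 1,3-dioxolane ketal and C4 as CH(CH3), (10S), C4 and C7 epimers | C[C@H]1CC(=O)C(C(=O)OC)CC2=C1CC1(OCCO1)C2C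
F5 | step 6 | ketal hydroxy ester: as 13 but with C3 as a 1,3-dioxolane ketal and C4 as CH(CH3), (7S,8R,10S), C4 epimers | O[C@@H]1C[C@H](C)C2=C(C[C@@H]1C(=O)OC)C(C)C1(OCCO1)C2
F6 | step 6 | ketal diol: as 14 but with C3 as a 1,3-dioxolane ketal and C4 as CH(CH3), (7S,8R,10S), C4 epimers | O[C@@H]1C[C@H](C)C2=C(C[C@@H]1C(C)(C)O)C(C)C1(OCCO1)C2
F0 | step 7 | none | none
F7 | step 8 | methyl (5S,6R,8S)-2-ethoxy-3,8-dimethyl-6-[(triethylsilyl)oxy]-1,4,5,6,7,8-hexahydroazulene-5-carboxylate | CC[Si](CC)(CC)O[C@@H]1C[C@H](C)C2=C(C[C@@H]1C(=O)OC)C(C)=C(OCC)C2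
F8 | step 8 | 2-[(5S,6R,8S)-2-ethoxy-3,8-dimethyl-6-[(triethylsilyl)oxy]-1,4,5,6,7,8-hexahydroazulen-5-yl]propan-2-ol | CC[Si](CC)(CC)O[C@@H]1C[C@H](C)C2=C(C[C@@H]1C(C)(C)O)C(C)=C(OCC)C2
F9 | step 8 | (5S,6R,8S,8aS)-6-hydroxy-5-(2-hydroxypropan-2-yl)-3,8-dimethyl-4,5,6,7,8,8a-hexahydroazulen-2(1H)-one (C1 epimer of 15) | O[C@@H]1C[C@H](C)[C@@H]2CC(=O)C(C)=C2C[C@@H]1C(C)(C)O
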